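Readings and results are calculated for substances that don't exist.

3 questions stand on this flask, and 2 earlier runs bear on them.

| flask | substrate | solid reagent | remark | time |
|---|---|---|---|---|
| zeta | 0.13 M | 0.20 M | run made earlier |  |
| delta | 0.30 M | 0.20 M | run made earlier |  |
| flask | 0.20 M | 0.200 M |  | 12 d |

| run | time / d | single product / % |
|---|---|---|
| zeta | 3.00 | 19 |
| zeta | 4.00 | 26 |
| zeta | 5.00 | 31 |
| zeta | 6.00 | 35 |
| zeta | 8.00 | 40 |
| zeta | 10.0 | 44 |
| delta | 3.00 | 11 |
| delta | 4.00 | 13 |
| delta | 5.00 | 15 |
| delta | 6.00 | 20 |
| delta | 8.00 | 24 |
| delta | 10.0 | 29 |

(scatter of a reading: 1.5 percentage points)

* when, up to 12 d, the flask holds most single product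
* the amount of single product, in percent of the substrate charged, at that time
* the first time at which single product reaches 21%, in the same percent

- as a solid, counted per litre of solution: solid reagent
- what may be going on: solid reagent <-> coupling partner; coupling partner + single product -> bis adduct + by-product; substrate + coupling partner -> single product + by-product; substrate + coupling partner -> other mono adduct + by-product; coupling partner + other mono adduct -> bis adduct + by-product; substrate <-> dormant form
- at the start none of the solid reagent is in solution

Read as concentrations, the runs come near one number. The delta run makes on average 0.00870 M/d of single product up to its last reading, and this straight-line rate, single product per litre per day while the run follows the supply and not the substrate charge, is the quantity to carry. The zeta run, charged with 0.13 M against 0.30 M, makes 0.00823 M/d up to its first reading, so the passage from solid reagent to coupling partner looks like the rate-limiting step.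

First way: 21% of the flask's charge is 0.0420 M, which the straight-line rate reaches at 4.83 d. Second way: that concentration is 14.0% of the delta charge, passed between 4.00 d and 5.00 d, and 32.3% of the zeta charge, passed between 5.00 d and 6.00 d. The delta bracket comes from the run that gave the rate, so it checks nothing; the zeta bracket comes from the other run, and the reckoned time stands just short of its lower end.

At 12 d the ways part. The line gives 52.2%, but the zeta run's last interval makes 0.00260 M/d, so that run has left the line. Extending each run's last slope gives 48.0% for zeta and 34.0% for delta. The flask's charge lies between those of the two runs and the line stands above both, so it is the way that cheats late. Both runs still rise at their last readings, so this reckoning puts the best time at 12 d, with an amount between those two extended values.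

The forecast, 12 d, 38% and 4.7 d, reasoned that “The flask lies between them.”

The flask holds most at 12.0 d, 42.3%, and reaches 21% at 4.38 d. At 12.0 d solid reagent stands at 0% of its charge, and at 120 d single product reads 42.4%. Up to 12 d the flask averages 0.00705 M/d of single product, which is 81.1% of the straight-line rate.

    solid reagent ⇌ coupling partner, rate k1*(cs1 - [coupling partner]) while solid is left; crystals form when [coupling partner] > cs1 (solubility = 18.0 mM, k = 1.20 × 10⁻⁵ /s)
    coupling partner + single product → bis adduct + by-product (k = 1.20 × 10⁻⁴ /M/s)
    substrate + coupling partner → single product + by-product (k = 0.00150 /M/s)
    substrate + coupling partner → other mono adduct + by-product (k = 9.20 × 10⁻⁴ /M/s)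
    coupling partner + other mono adduct → bis adduct + by-product (k = 0.00100 /M/s)
    substrate ⇌ dormant form (K = 1.30, k = 8.40 × 10⁻⁶ /s)

For the same flask with 0.12 M of substrate, the straight-line rate gives 87.0% at 12 d, beyond the zeta run's 44% at 10.0 d, so that flask should leave the line early. Computed, it peaks at 43.9% and stands at 41.6% at 12.0 d, with bis adduct at 49.0%.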